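**Plan**

1. Locants: flavone O1–C8a as usual; cyclohexene C1 (bonded to flavone C8), C2=C3(CH3), C4H2, C5 (diacetoxy/dihydroxyphenyl), C6 (aroyl). The retrosynthesis removes four aryl acetates and then cuts C8–C1.
2. Enabling feature: C1 is the secondary end of the allyl system C1–C2–C3(CH3), whose tertiary end makes the allyl cation easy to reach from an allylic acetate. C8 is the free carbon of the phloroglucinol-type A ring, ortho to 7-OH and O1 and para to 5-OH. The union is a Friedel–Crafts allylation.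
3. The cyclohexenyl acetate is cut at C1–C6 and C4–C5 (Diels–Alder of acetylated morachalcone A with 1-acetoxy-3-methylbutadiene); the chalcone is cut at Cα=Cβ (Claisen–Schmidt).
4. The flavone is cut at O1–C2 (cyclodehydration), at C2–C3 (enolate C-acylation) and at C3–CH2 (enolate prenylation of silylated phloroacetophenone).
5. Forward order: chalcone, then the cyclohexene ring; separately the pyranone ring of the flavone; union of the halves; deacetylation.
6. Stereochemistry: C5 and C6 come from the chiral-borate Diels–Alder (catalyst-controlled face, E-alkene gives trans). C1 is set in the union, anti to the C6 aroyl group. The configuration of the acetate carbon is irrelevant because it is erased.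

Key step: step 16

Remark: which antipode of VANOL delivers the (5R,6S) adduct with this diene is to be established by a trial run. Abbreviations: prenyl = 3-methylbut-2-en-1-yl, TBS = tert-butyldimethylsilyl, MOM = methoxymethyl.

**Part A – cyclohexenyl electrophile**

Step 1
Reactants: 1 2,4-dihydroxyacetophenone; 2 prenyl bromide
Product: 3 1-[2,4-dihydroxy-3-prenylphenyl]ethan-1-one
Conditions: KOH (10% aq), 0 °C → rt
Reagents that add atoms: none
Why: Aqueous-alkali C-alkylation of the ambident resorcinol phenoxide should place the prenyl group at C3, the carbon activated by both oxygens, water favouring C- over O-alkylation (5-prenyl and O-prenyl isomers are separated).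

Step 2
Reactants: 4 2,4-dihydroxybenzaldehyde
Product: 5 2,4-bis(methoxymethoxy)benzaldehyde
Conditions: MOMCl (2.6 eq), i-Pr2NEt (3 eq), CH2Cl2, 0 °C → rt
Reagents that add atoms: chloromethyl methyl ether, COCCl
Why: Williamson-type MOM protection masks both phenols so that the aldehyde stays electrophilic in the alkaline aldol step.

Step 3
Reactants: 3 1-[2,4-dihydroxy-3-prenylphenyl]ethan-1-one; 5 2,4-bis(methoxymethoxy)benzaldehyde
Product: 6 (E)-3-[2,4-bis(methoxymethoxy)phenyl]-1-[2,4-dihydroxy-3-prenylphenyl]prop-2-en-1-one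
Conditions: KOH (50% aq), EtOH, rt
Reagents that add atoms: none
Why: Claisen–Schmidt condensation, in which the ketone enolate adds to the non-enolizable aldehyde and E1cB dehydration gives the (E)-enone; MOM ethers and the prenyl group are inert to hydroxide.

Step 4
Reactants: 6 the bis-MOM chalcone
Product: 7 (E)-1-[2,4-dihydroxy-3-prenylphenyl]-3-(2,4-dihydroxyphenyl)prop-2-en-1-one (morachalcone A)
Conditions: 3 M HCl, MeOH, 50 °C, short reaction time
Reagents that add atoms: none
Why: Acid-catalysed methanolysis of the MOM acetals, the usual deprotection for 3'-prenyl-2'-hydroxychalcones, should leave the prenyl alkene and the enone intact if kept short.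

Step 5
Reactants: 7 morachalcone A
Product: 8 (E)-1-[4-acetoxy-2-hydroxy-3-prenylphenyl]-3-(2,4-diacetoxyphenyl)prop-2-en-1-one
Conditions: Ac2O (3.2 eq), pyridine, CH2Cl2, 0 °C
Reagents that add atoms: acetic anhydride, CC(=O)OC(C)=O
Why: Chemoselective O-acetylation takes the three free phenols, while the 2'-OH, hydrogen-bonded to the ketone and flanked by the prenyl group, stays free as the boron-binding site for step 7.

Step 6
Reactants: 9 3-methylbut-2-enal
Product: 10 (E)-3-methylbuta-1,3-dien-1-yl acetate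
Conditions: isopropenyl acetate, TsOH (cat.), Cu(OAc)2 (cat.), reflux with removal of acetone
Reagents that add atoms: isopropenyl acetate, CC(=C)OC(C)=O
Why: Acid-catalysed enol-ester exchange (dienol acetate formation) through γ-deprotonation of the enal should give the conjugated dienyl acetate, mainly E.

Step 7
Reactants: 8 the triacetyl 2'-hydroxychalcone; 10 (E)-3-methylbuta-1,3-dien-1-yl acetate
Product: 11 (5R,6S)-6-[4-acetoxy-2-hydroxy-3-prenylbenzoyl]-5-(2,4-diacetoxyphenyl)-3-methylcyclohex-2-en-1-yl acetate (C1 epimers; endo 1R expected to predominate)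
Conditions: 10 (4 eq), VANOL (20 mol%, antipode giving the (5R,6S) adduct), B(OPh)3 (20 mol%), 4 Å MS, PhCF3, rt
Reagents that add atoms: none
Why: Asymmetric Diels–Alder reaction of a 2'-hydroxychalcone bound as a chiral borate chelate, which lowers the enone LUMO and shields one face; the E-alkene fixes C5/C6 as trans, and the 1-acetoxy and 3-methyl groups both direct the bond from the acetoxy carbon to the carbonyl-bearing carbon.

Step 8
Reactants: 11 the Diels–Alder adduct
Product: 12 (5R,6S)-6-[2,4-diacetoxy-3-prenylbenzoyl]-5-(2,4-diacetoxyphenyl)-3-methylcyclohex-2-en-1-yl acetate (C1 epimers)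
Conditions: Ac2O (1.5 eq), DMAP (10 mol%), pyridine, CH2Cl2, 0 °C
Reagents that add atoms: acetic anhydride, CC(=O)OC(C)=O
Why: DMAP-catalysed acetylation caps the chelated phenol so that it cannot trap the allyl cation of step 16 as a chromanone; the mild base at 0 °C should not eliminate the β-acetoxy group.

**Part B – flavone nucleophile**

Step 9
Reactants: 13 2',4',6'-trihydroxyacetophenone
Product: 14 1-[2,4-bis(tert-butyldimethylsilyloxy)-6-hydroxyphenyl]ethan-1-one
Conditions: TBSCl (2.1 eq), imidazole, CH2Cl2–DMF, 0 °C → rt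
Reagents that add atoms: tert-butyldimethylsilyl chloride, CC(C)(C)[Si](C)(C)Cl
Why: Selective silylation takes the 4-OH and one ortho OH; the last ortho OH is deactivated by its hydrogen bond to the acetyl group.

Step 10
Reactants: 14 the bis-silyl ketone; 2 prenyl bromide
Product: 15 1-[2,4-bis(tert-butyldimethylsilyloxy)-6-hydroxyphenyl]-5-methylhex-4-en-1-one
Conditions: LDA (2.2 eq), THF, −78 °C; then 2, −78 → −20 °C; aq NH4Cl
Reagents that add atoms: none
Why: Enolate alkylation of the phenoxide/enolate dianion of an o-hydroxyacetophenone, the carbon terminus reacting with the allylic bromide (SN2) and placing the future 3-prenyl group.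

Step 11
Reactants: 16 methyl 2,4-dihydroxybenzoate; 2 prenyl bromide
Product: 17 methyl 2-hydroxy-4-(prenyloxy)benzoate
Conditions: K2CO3, acetone, reflux
Reagents that add atoms: none
Why: Regioselective Williamson ether synthesis at the 4-OH, the 2-OH being hydrogen-bonded to the ester.

Step 12
Reactants: 17 methyl 2-hydroxy-4-(prenyloxy)benzoate
Product: 18 2-hydroxy-4-(prenyloxy)benzoic acid
Conditions: LiOH, THF–MeOH–H2O, 60 °C; then 1 M HCl, 0 °C
Reagents that add atoms: lithium hydroxide (its oxygen becomes the carboxyl OH), [Li+].[OH-]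
Why: Ester saponification (BAc2); the aryl prenyl ether is stable to base and the acidification is brief and cold.

Step 13
Reactants: 18 2-hydroxy-4-(prenyloxy)benzoic acid
Product: 19 tert-butyldimethylsilyl 2-(tert-butyldimethylsilyloxy)-4-(prenyloxy)benzoate
Conditions: TBSCl (2.4 eq), imidazole, DMF, rt
Reagents that add atoms: tert-butyldimethylsilyl chloride, CC(C)(C)[Si](C)(C)Cl
Why: Silylation of both the acid and the salicylic OH; the silyl ester is the precursor of the acid chloride under neutral conditions.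

Step 14
Reactants: 15 the α-prenyl ketone; 19 the silyl ester
Product: 21 1-[2,4-bis(tert-butyldimethylsilyloxy)-6-hydroxyphenyl]-2-prenyl-3-[2-(tert-butyldimethylsilyloxy)-4-(prenyloxy)phenyl]propane-1,3-dione (racemic at C2 and enolizable), via aroyl chloride 20 (not isolated)
Conditions: 19: (COCl)2, DMF (cat.), CH2Cl2, 0 °C → rt, evaporate; 15: LiHMDS (3.2 eq), THF, −78 °C, then 20, −78 → 0 °C
Reagents that add atoms: none
Why: Claisen-type C-acylation of a ketone enolate: the silyl ester gives the acid chloride without HCl (which protects the prenyl ether), and any O-aroyl ester formed should rearrange to the β-diketone under the excess base (Baker–Venkataraman).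

Step 15
Reactants: 21 the β-diketone
Product: 23 5,7-dihydroxy-2-[2-hydroxy-4-(prenyloxy)phenyl]-3-prenyl-4H-chromen-4-one, via tris-silyl flavone 22 (not isolated)
Conditions: AcOH, 70 °C; evaporate; then TBAF (3.5 eq), AcOH (4 eq), THF, 0 °C
Reagents that add atoms: none
Why: Cyclodehydration of an o-hydroxyaryl β-diketone to the chromen-4-one, then fluoride desilylation; the acid-stable 2'-O-silyl group is kept until the ring has closed, so only the phloroglucinol oxygen can cyclize.

**Part C – union and deprotection**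

Step 16
Reactants: 12 the cyclohexenyl acetate (both C1 epimers); 23 the flavone triol
Product: 24 8-[(1S,5R,6S)-6-(2,4-diacetoxy-3-prenylbenzoyl)-5-(2,4-diacetoxyphenyl)-3-methylcyclohex-2-en-1-yl]-5,7-dihydroxy-2-[2-hydroxy-4-(prenyloxy)phenyl]-3-prenyl-4H-chromen-4-one
Conditions: Sc(OTf)3 (20 mol%), 4 Å MS, CH2Cl2–MeNO2 (4:1), −20 → 0 °C; 23 in 1.5-fold excess
Reagents that add atoms: none
Why: The Lewis acid ionizes the allylic acetate of either C1 epimer to the same cyclohexenyl allyl cation C1–C2–C3(CH3), which is attacked by C8 of 23 in a Friedel–Crafts (SEAr) allylation followed by loss of the C8 proton. The closest known reactions are the acid-mediated coupling of p-mentha-2,8-dien-1-ol with resorcinols and phloroglucinols (cannabidiol-type coupling) and Sc(OTf)3-catalysed Friedel–Crafts allylations with allylic acetates. No ring is closed. The new stereocentre C1 is controlled by the neighbouring C6: the arene should add to the face anti to the pseudoequatorial aroyl group, giving the all-trans, all-equatorial (1S,5R,6S) ring, which is also the thermodynamic isomer, so any reversibility or C6 enolization should converge on it. On the cation, C1 (secondary) should win over C3, where attack would give a hindered and readily re-ionized quaternary centre. On the nucleophile, the free 7-OH should direct to C8 (ortho to 7-OH and O1, para to 5-OH) by analogy with Mannich, Duff and Claisen chemistry of 5,7-dihydroxyflavones; the rings of 12 are deactivated as acetates, the B ring is a less nucleophilic resorcinol monoether, and any O-allylation is reversible under the acid.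

Step 17
Reactants: 24 the coupled tetraacetate
Product: 25 8-[(1S,5R,6S)-6-(2,4-dihydroxy-3-prenylbenzoyl)-5-(2,4-dihydroxyphenyl)-3-methylcyclohex-2-en-1-yl]-5,7-dihydroxy-2-[2-hydroxy-4-(prenyloxy)phenyl]-3-prenyl-4H-chromen-4-one (CNP0082413.1)
Conditions: K2CO3, MeOH–THF (degassed, Ar), 0 °C → rt; then pH 5 buffer
Reagents that add atoms: none
Why: Base-catalysed transesterification removes the four aryl acetates; the prenyl groups and the prenyl ether are untouched, and the enolizable C6 is already in its thermodynamic all-trans arrangement.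

**Compound list**

1 | 2,4-dihydroxyacetophenone | CC(=O)c1ccc(O)cc1O | starting material
2 | prenyl bromide (1-bromo-3-methylbut-2-ene) | CC(C)=CCBr | starting material
3 | 1-[2,4-dihydroxy-3-prenylphenyl]ethan-1-one | CC(=O)c1ccc(O)c(CC=C(C)C)c1O | intermediate
4 | 2,4-dihydroxybenzaldehyde | O=Cc1ccc(O)cc1O | starting material
5 | 2,4-bis(methoxymethoxy)benzaldehyde | COCOc1ccc(C=O)c(OCOC)c1 | intermediate
6 | (E)-3-[2,4-bis(methoxymethoxy)phenyl]-1-[2,4-dihydroxy-3-prenylphenyl]prop-2-en-1-one | COCOc1ccc(/C=C/C(=O)c2ccc(O)c(CC=C(C)C)c2O)c(OCOC)c1 | intermediate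
7 | morachalcone A, (E)-1-[2,4-dihydroxy-3-prenylphenyl]-3-(2,4-dihydroxyphenyl)prop-2-en-1-one | O=C(/C=C/c1ccc(O)cc1O)c1ccc(O)c(CC=C(C)C)c1O | intermediate
8 | (E)-1-[4-acetoxy-2-hydroxy-3-prenylphenyl]-3-(2,4-diacetoxyphenyl)prop-2-en-1-one | CC(=O)Oc1ccc(/C=C/C(=O)c2ccc(OC(C)=O)c(CC=C(C)C)c2O)c(OC(C)=O)c1 | intermediate
9 | 3-methylbut-2-enal | CC(C)=CC=O | starting material
10 | (E)-3-methylbuta-1,3-dien-1-yl acetate | CC(=O)O/C=C/C(C)=C | intermediate
11 | (5R,6S)-6-[4-acetoxy-2-hydroxy-3-prenylbenzoyl]-5-(2,4-diacetoxyphenyl)-3-methylcyclohex-2-en-1-yl acetate, C1 epimers | CC(=O)OC1C=C(C)C[C@@H](c2ccc(OC(C)=O)cc2OC(C)=O)[C@@H]1C(=O)c1ccc(OC(C)=O)c(CC=C(C)C)c1O | intermediate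
12 | (5R,6S)-6-[2,4-diacetoxy-3-prenylbenzoyl]-5-(2,4-diacetoxyphenyl)-3-methylcyclohex-2-en-1-yl acetate, C1 epimers | CC(=O)OC1C=C(C)C[C@@H](c2ccc(OC(C)=O)cc2OC(C)=O)[C@@H]1C(=O)c1ccc(OC(C)=O)c(CC=C(C)C)c1OC(C)=O | intermediate
13 | 2',4',6'-trihydroxyacetophenone | CC(=O)c1c(O)cc(O)cc1O | starting material
14 | 1-[2,4-bis(tert-butyldimethylsilyloxy)-6-hydroxyphenyl]ethan-1-one | CC(=O)c1c(O)cc(O[Si](C)(C)C(C)(C)C)cc1O[Si](C)(C)C(C)(C)C | intermediate
15 | 1-[2,4-bis(tert-butyldimethylsilyloxy)-6-hydroxyphenyl]-5-methylhex-4-en-1-one | CC(C)=CCCC(=O)c1c(O)cc(O[Si](C)(C)C(C)(C)C)cc1O[Si](C)(C)C(C)(C)C | intermediate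
16 | methyl 2,4-dihydroxybenzoate | COC(=O)c1ccc(O)cc1O | starting material
17 | methyl 2-hydroxy-4-(prenyloxy)benzoate | COC(=O)c1ccc(OCC=C(C)C)cc1O | intermediate
18 | 2-hydroxy-4-(prenyloxy)benzoic acid | OC(=O)c1ccc(OCC=C(C)C)cc1O | intermediate
19 | tert-butyldimethylsilyl 2-(tert-butyldimethylsilyloxy)-4-(prenyloxy)benzoate | CC(C)=CCOc1ccc(C(=O)O[Si](C)(C)C(C)(C)C)c(O[Si](C)(C)C(C)(C)C)c1 | intermediate
20 | 2-(tert-butyldimethylsilyloxy)-4-(prenyloxy)benzoyl chloride | CC(C)=CCOc1ccc(C(Cl)=O)c(O[Si](C)(C)C(C)(C)C)c1 | intermediate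
21 | 1-[2,4-bis(tert-butyldimethylsilyloxy)-6-hydroxyphenyl]-2-prenyl-3-[2-(tert-butyldimethylsilyloxy)-4-(prenyloxy)phenyl]propane-1,3-dione, racemic at C2 | CC(C)=CCOc1ccc(C(=O)C(CC=C(C)C)C(=O)c2c(O)cc(O[Si](C)(C)C(C)(C)C)cc2O[Si](C)(C)C(C)(C)C)c(O[Si](C)(C)C(C)(C)C)c1 | intermediate
22 | 5,7-bis(tert-butyldimethylsilyloxy)-2-[2-(tert-butyldimethylsilyloxy)-4-(prenyloxy)phenyl]-3-prenyl-4H-chromen-4-one | CC(C)=CCOc1ccc(-c2oc3cc(O[Si](C)(C)C(C)(C)C)cc(O[Si](C)(C)C(C)(C)C)c3c(=O)c2CC=C(C)C)c(O[Si](C)(C)C(C)(C)C)c1 | intermediate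
23 | 5,7-dihydroxy-2-[2-hydroxy-4-(prenyloxy)phenyl]-3-prenyl-4H-chromen-4-one | CC(C)=CCOc1ccc(-c2oc3cc(O)cc(O)c3c(=O)c2CC=C(C)C)c(O)c1 | intermediate
24 | 8-[(1S,5R,6S)-6-(2,4-diacetoxy-3-prenylbenzoyl)-5-(2,4-diacetoxyphenyl)-3-methylcyclohex-2-en-1-yl]-5,7-dihydroxy-2-[2-hydroxy-4-(prenyloxy)phenyl]-3-prenyl-4H-chromen-4-one | CC(C)=CCOc1ccc(-c2oc3c([C@H]4C=C(C)C[C@@H](c5ccc(OC(C)=O)cc5OC(C)=O)[C@@H]4C(=O)c4ccc(OC(C)=O)c(CC=C(C)C)c4OC(C)=O)c(O)cc(O)c3c(=O)c2CC=C(C)C)c(O)c1 | intermediate
25 | 8-[(1S,5R,6S)-6-(2,4-dihydroxy-3-prenylbenzoyl)-5-(2,4-dihydroxyphenyl)-3-methylcyclohex-2-en-1-yl]-5,7-dihydroxy-2-[2-hydroxy-4-(prenyloxy)phenyl]-3-prenyl-4H-chromen-4-one | CC(C)=CCOc1ccc(-c2oc3c([C@H]4C=C(C)C[C@@H](c5ccc(O)cc5O)[C@@H]4C(=O)c4ccc(O)c(CC=C(C)C)c4O)c(O)cc(O)c3c(=O)c2CC=C(C)C)c(O)c1 | target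

**Step count and risks**

Total steps: 17. Longest linear sequence: 8 (steps 1, 3, 4, 5, 7, 8, 16, 17).

Steps most likely to fail:

Step 16. The cation may attack C6 of the flavone or an oxygen, the Lewis acid may ionize the aryl prenyl ether, and the cation may lose the C6 proton to a dienone whose conjugate re-addition would have the wrong facial preference. The fallback sets out from 14 and comes back at 24; it fixes the site with a halogen and works without acid. Iodination of 14 ortho to its free phenol (BnMe3N·ICl2, NaHCO3, CH2Cl2–MeOH) should give 1-[4,6-bis(tert-butyldimethylsilyloxy)-2-hydroxy-3-iodophenyl]ethan-1-one F1. Repeating step 10 gives the α-prenyl iodo ketone F2, repeating step 14 gives the iodo β-diketone F3, and the acetic acid half of step 15 gives the 8-iodo-tris(silyl)flavone F4. Miyaura borylation (B2pin2, Pd(dppf)Cl2, KOAc, dioxane) gives the 8-pinacolboronate F5. A Pd(0)-catalysed allyl–aryl Suzuki–Miyaura coupling of F5 with the endo (1R) epimer of 12 should proceed by oxidative addition with inversion and reductive elimination with retention, placing the aryl group trans to the aroyl group in the coupled tris(silyl) tetraacetate F6. TBAF/AcOH then returns 24.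

Step 7. The β-acetoxy ketone may lose acetic acid under the boron Lewis acid, the dienyl acetate may compete for boron and slow the cycloaddition, and facial discrimination may be insufficient with this diene. The fallback sets out from 9 and 8 and comes back at 24; it uses a silyl dienol ether and a hydroxyl leaving group. TBSOTf/Et3N converts 9 into (E)-tert-butyldimethyl[(3-methylbuta-1,3-dien-1-yl)oxy]silane F7, a more reactive diene whose silyloxy group is a poor nucleofuge. Cycloaddition with 8 under the borate (the enantiomer that sets C5 and C6 as in 11) gives the silyl ether adduct F8, and acetylation as in step 8 gives the tetraacetate silyl ether F9. HF·pyridine unmasks the allylic alcohol F10 just before the union; it is ionized in step 16 in place of 12 and leads to 24.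

Step 14. Acylation may stop at the O-aroyl ester, silyl groups may migrate between phenolic oxygens under the amide base, and the hindered α-branched enolate may react slowly. The fallback sets out from 19 and 15 and comes back at 21; it separates esterification from acyl transfer. Selective hydrolysis of the silyl ester of 19 (AcOH–THF–H2O) gives 2-(tert-butyldimethylsilyloxy)-4-(prenyloxy)benzoic acid F11. Steglich esterification with 15 (EDC, DMAP) gives the aryl ester F12, and a discrete Baker–Venkataraman rearrangement (LiHMDS, THF, −78 → 0 °C) gives 21.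

**Further compounds**

F1 | step 16 | 1-[4,6-bis(tert-butyldimethylsilyloxy)-2-hydroxy-3-iodophenyl]ethan-1-one | CC(=O)c1c(O)c(I)c(O[Si](C)(C)C(C)(C)C)cc1O[Si](C)(C)C(C)(C)C
F2 | step 16 | 1-[4,6-bis(tert-butyldimethylsilyloxy)-2-hydroxy-3-iodophenyl]-5-methylhex-4-en-1-one | CC(C)=CCCC(=O)c1c(O)c(I)c(O[Si](C)(C)C(C)(C)C)cc1O[Si](C)(C)C(C)(C)C
F3 | step 16 | 1-[4,6-bis(tert-butyldimethylsilyloxy)-2-hydroxy-3-iodophenyl]-2-prenyl-3-[2-(tert-butyldimethylsilyloxy)-4-(prenyloxy)phenyl]propane-1,3-dione | CC(C)=CCOc1ccc(C(=O)C(CC=C(C)C)C(=O)c2c(O)c(I)c(O[Si](C)(C)C(C)(C)C)cc2O[Si](C)(C)C(C)(C)C)c(O[Si](C)(C)C(C)(C)C)c1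
F4 | step 16 | 5,7-bis(tert-butyldimethylsilyloxy)-8-iodo-2-[2-(tert-butyldimethylsilyloxy)-4-(prenyloxy)phenyl]-3-prenyl-4H-chromen-4-one | CC(C)=CCOc1ccc(-c2oc3c(I)c(O[Si](C)(C)C(C)(C)C)cc(O[Si](C)(C)C(C)(C)C)c3c(=O)c2CC=C(C)C)c(O[Si](C)(C)C(C)(C)C)c1
F5 | step 16 | 5,7-bis(tert-butyldimethylsilyloxy)-8-(4,4,5,5-tetramethyl-1,3,2-dioxaborolan-2-yl)-2-[2-(tert-butyldimethylsilyloxy)-4-(prenyloxy)phenyl]-3-prenyl-4H-chromen-4-one | CC(C)=CCOc1ccc(-c2oc3c(B4OC(C)(C)C(C)(C)O4)c(O[Si](C)(C)C(C)(C)C)cc(O[Si](C)(C)C(C)(C)C)c3c(=O)c2CC=C(C)C)c(O[Si](C)(C)C(C)(C)C)c1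
F6 | step 16 | 8-[(1S,5R,6S)-6-(2,4-diacetoxy-3-prenylbenzoyl)-5-(2,4-diacetoxyphenyl)-3-methylcyclohex-2-en-1-yl]-5,7-bis(tert-butyldimethylsilyloxy)-2-[2-(tert-butyldimethylsilyloxy)-4-(prenyloxy)phenyl]-3-prenyl-4H-chromen-4-one | CC(C)=CCOc1ccc(-c2oc3c([C@H]4C=C(C)C[C@@H](c5ccc(OC(C)=O)cc5OC(C)=O)[C@@H]4C(=O)c4ccc(OC(C)=O)c(CC=C(C)C)c4OC(C)=O)c(O[Si](C)(C)C(C)(C)C)cc(O[Si](C)(C)C(C)(C)C)c3c(=O)c2CC=C(C)C)c(O[Si](C)(C)C(C)(C)C)c1
F7 | step 7 | (E)-tert-butyldimethyl[(3-methylbuta-1,3-dien-1-yl)oxy]silane | C=C(C)/C=C/O[Si](C)(C)C(C)(C)C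
F8 | step 7 | [(1S,6R)-2-(tert-butyldimethylsilyloxy)-6-(2,4-diacetoxyphenyl)-4-methylcyclohex-3-en-1-yl](4-acetoxy-2-hydroxy-3-prenylphenyl)methanone, epimers at the silyloxy carbon | CC(C)(C)[Si](C)(C)OC1C=C(C)C[C@@H](c2ccc(OC(C)=O)cc2OC(C)=O)[C@@H]1C(=O)c1ccc(OC(C)=O)c(CC=C(C)C)c1O
F9 | step 7 | [(1S,6R)-2-(tert-butyldimethylsilyloxy)-6-(2,4-diacetoxyphenyl)-4-methylcyclohex-3-en-1-yl](2,4-diacetoxy-3-prenylphenyl)methanone, epimers at the silyloxy carbon | CC(C)(C)[Si](C)(C)OC1C=C(C)C[C@@H](c2ccc(OC(C)=O)cc2OC(C)=O)[C@@H]1C(=O)c1ccc(OC(C)=O)c(CC=C(C)C)c1OC(C)=O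
F10 | step 7 | [(1S,6R)-6-(2,4-diacetoxyphenyl)-2-hydroxy-4-methylcyclohex-3-en-1-yl](2,4-diacetoxy-3-prenylphenyl)methanone, epimers at the carbinol carbon | OC1C=C(C)C[C@@H](c2ccc(OC(C)=O)cc2OC(C)=O)[C@@H]1C(=O)c1ccc(OC(C)=O)c(CC=C(C)C)c1OC(C)=O
F11 | step 14 | 2-(tert-butyldimethylsilyloxy)-4-(prenyloxy)benzoic acid | CC(C)=CCOc1ccc(C(=O)O)c(O[Si](C)(C)C(C)(C)C)c1
F12 | step 14 | 3,5-bis(tert-butyldimethylsilyloxy)-2-(5-methylhex-4-enoyl)phenyl 2-(tert-butyldimethylsilyloxy)-4-(prenyloxy)benzoate | CC(C)=CCCC(=O)c1c(OC(=O)c2ccc(OCC=C(C)C)cc2O[Si](C)(C)C(C)(C)C)cc(O[Si](C)(C)C(C)(C)C)cc1O[Si](C)(C)C(C)(C)C
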